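**Assumptions (one line each)**
- Side-chain locants follow tocotrienol numbering (C1′ is attached to chroman C2); the target is (2R, 9′R, 3′E, 7′E).
- The route is a proposal and has not been run; the ligand antipode in step 3 is assigned by analogy from my recollection of Trost vinyl-epoxide etherifications ((S,S)-ligand gives (R)-2-alkoxybut-3-en-1-ols). If the first run gives (R)-5, use the (S,S)-ligand; nothing else changes.

**Retrosynthetic overview**
1. Target ⇒ global desilylation ⇒ C1′–C2′ disconnection into (S)-chromanylmethyl triflate 7 and the α-sulfonyl anion of (8R)-8-silyloxyfarnesyl phenyl sulfone 13; the sulfone is removed with Pd/LiBHEt3.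
2. Sulfone 13 ⇒ geranyl phenyl sulfone: terminal SeO2 oxidation to the (E)-enal, Brown allylation to set C9′ (R), cross-metathesis with 2-methyl-2-butene to install the prenyl terminus.
3. Chroman 7 (the only ring formed): O1–C2 bond and C2 stereocentre by Pd-catalysed asymmetric etherification of bromophenol 3 with isoprene monoepoxide, then the pyran ring is closed onto the existing arene (C4–C4a) by hydroboration/intramolecular B-alkyl Suzuki coupling.
4. Bromophenol 3 ⇐ methylhydroquinone (selective mono-silylation, ortho-bromination).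

**Route**

Step 1
Reactants: 1, 2-methylhydroquinone
Product: 2, 2-methyl-4-(triisopropylsilyloxy)phenol
Conditions: TIPSCl (1.0 equiv), imidazole, DMF, −10 °C → rt; chromatography
Reagents that add atoms: triisopropylsilyl chloride, CC(C)[Si](Cl)(C(C)C)C(C)C
Why: Selective mono-silylation, because the bulky silyl chloride reacts at the unhindered 4-OH in preference to the OH flanked by the ortho-methyl, and the aryl TIPS ether survives every later step until fluoride.

Step 2
Reactants: 2
Product: 3, 2-bromo-6-methyl-4-(triisopropylsilyloxy)phenol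
Conditions: NBS (1.0 equiv), i-Pr2NH (10 mol%), CH2Cl2, −20 → 0 °C, dark
Reagents that add atoms: N-bromosuccinimide, O=C1CCC(=O)N1Br
Why: Electrophilic aromatic bromination directed ortho to the free phenol (para is blocked by OTIPS, the other ortho position carries CH3), so one regioisomer forms, and low temperature limits oxidation to the quinone.

Step 3
Reactants: 3; 4, 2-methyl-2-vinyloxirane (isoprene monoepoxide, racemic)
Product: 5, (2S)-2-[2-bromo-6-methyl-4-(triisopropylsilyloxy)phenoxy]-2-methylbut-3-en-1-ol
Conditions: Pd2(dba)3·CHCl3 (1 mol%), (R,R)-DACH-phenyl Trost ligand (3 mol%), CH2Cl2, rt, slow addition of 4 (1.3 equiv)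
Reagents that add atoms: none beyond reactant 4
Why: Trost Pd-catalysed asymmetric allylic etherification run as a dynamic kinetic asymmetric transformation: both epoxide enantiomers ionise to interconverting π-allyl-Pd complexes, the alkoxide released directs the phenol to the proximal tertiary terminus, and the chiral ligand sets the (S) tertiary ether centre (future C2).

Step 4
Reactants: 5
Product: 6, [(2S)-2,8-dimethyl-6-(triisopropylsilyloxy)chroman-2-yl]methanol
Conditions: 9-BBN (2.5 equiv), THF, 0 °C → rt; then Pd(dppf)Cl2 (5 mol%), aq K3PO4, THF/DMF, 65 °C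
Reagents that add atoms: none (9-BBN delivers H only; boron is lost)
Why: Anti-Markovnikov hydroboration of the only alkene followed by intramolecular B-alkyl Suzuki–Miyaura coupling onto the ortho C–Br closes the six-membered pyran ring (C4–C4a) without touching the quaternary stereocentre.

Step 5
Reactants: 6
Product: 7, [(2S)-2,8-dimethyl-6-(triisopropylsilyloxy)chroman-2-yl]methyl trifluoromethanesulfonate
Conditions: Tf2O, 2,6-lutidine, CH2Cl2, −78 °C; short silica plug, use at once
Reagents that add atoms: triflic anhydride, O=S(=O)(OS(=O)(=O)C(F)(F)F)C(F)(F)F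
Why: O-sulfonylation gives the leaving group needed for SN2 at a neopentyl-type CH2, which has no β-hydrogen on the quaternary carbon and so cannot eliminate.

Step 6
Reactants: 8, geranyl bromide
Product: 9, geranyl phenyl sulfone, [(2E)-3,7-dimethylocta-2,6-dienyl]sulfonylbenzene
Conditions: PhSO2Na, DMF, rt
Reagents that add atoms: sodium benzenesulfinate, [Na+].[O-]S(=O)c1ccccc1
Why: SN2 S-alkylation of the sulfinate by the primary allylic bromide, which keeps the 2E olefin.

Step 7
Reactants: 9
Product: 10, (2E,6E)-2,6-dimethyl-8-(phenylsulfonyl)octa-2,6-dienal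
Conditions: SeO2 (0.5 equiv), t-BuOOH, salicylic acid (cat.), CH2Cl2, rt; then MnO2, CH2Cl2 on the crude alcohol/aldehyde mixture
Reagents that add atoms: selenium dioxide, O=[Se]=O, with tert-butyl hydroperoxide, CC(C)(C)OO (one oxygen atom)
Why: Sharpless SeO2 allylic oxidation (ene then [2,3]-shift) is selective for the E-methyl of the terminal trisubstituted alkene, since the olefin next to the sulfone is deactivated, and MnO2 converges the mixture on the (E)-enal.

Step 8
Reactants: 10
Product: 11, (4R,5E,9E)-5,9-dimethyl-11-(phenylsulfonyl)undeca-1,5,9-trien-4-ol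
Conditions: (+)-Ipc2B(allyl) [from (+)-Ipc2BOMe, the (−)-α-pinene series, plus allylMgBr], Et2O, −78 °C; NaBO3·4H2O workup
Reagents that add atoms: allylmagnesium bromide, C=CC[Mg]Br (allyl group, delivered through the chiral borane)
Why: Brown asymmetric allylboration through a closed chair transition state; the (+)-reagent attacks the Re face of the enal carbonyl to give the (R)-carbinol (future C9′), the mirror image of the (S) outcome I recall for (−)-Ipc2B(allyl) with α-methyl enals.

Step 9
Reactants: 11
Product: 12, (2E,6E,8R)-3,7,11-trimethyl-1-(phenylsulfonyl)dodeca-2,6,10-trien-8-ol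
Conditions: Grubbs II (3 mol%), 2-methyl-2-butene/CH2Cl2, rt → 35 °C
Reagents that add atoms: 2-methyl-2-butene, CC=C(C)C (isopropylidene unit)
Why: Olefin cross-metathesis converts the terminal vinyl group into the prenyl terminus, while the existing trisubstituted alkenes are far less reactive and the carbinol centre is not involved.

Step 10
Reactants: 12
Product: 13, (2E,6E,8R)-8-(tert-butyldimethylsilyloxy)-3,7,11-trimethyldodeca-2,6,10-trienyl phenyl sulfone
Conditions: TBSCl, imidazole, DMF, rt
Reagents that add atoms: tert-butyldimethylsilyl chloride, CC(C)(C)[Si](C)(C)Cl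
Why: Silyl protection leaves the α-sulfonyl C–H as the only acidic site for the coupling and allows one fluoride step to finish the synthesis.

Step 11
Reactants: 13; 7
Product: 14, (2S)-2-[(3E,7E,9R)-9-(tert-butyldimethylsilyloxy)-4,8,12-trimethyl-2-(phenylsulfonyl)trideca-3,7,11-trienyl]-2,8-dimethyl-6-(triisopropylsilyloxy)chroman, epimeric mixture at C2′ (the C2 label is S only because the sulfonyl group changes CIP priority; no bond at C2 changes)
Conditions: n-BuLi (1.05 equiv), THF/HMPA, −78 °C; add 7; −78 → −40 °C
Reagents that add atoms: none beyond the two reactants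
Why: α-Alkylation of the allylic sulfonyl carbanion with the primary triflate (Julia-type sulfone alkylation) forms C1′–C2′, and the new C2′ centre is removed in the next step.

Step 12
Reactants: 14
Product: 15, (2R)-2-[(3E,7E,9R)-9-(tert-butyldimethylsilyloxy)-4,8,12-trimethyltrideca-3,7,11-trienyl]-2,8-dimethyl-6-(triisopropylsilyloxy)chroman
Conditions: PdCl2(dppp) (10 mol%), LiBHEt3 (3 equiv), THF, 0 °C
Reagents that add atoms: none (hydride only)
Why: Pd-catalysed reductive desulfonylation of the allylic sulfone via a π-allyl-Pd hydride delivers H to the less substituted terminus, which keeps the C3′=C4′ alkene in place and E; the silyl ethers are inert.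

Step 13
Reactants: 15
Product: 16, sargachromanol C, (2R)-2-[(3E,7E,9R)-9-hydroxy-4,8,12-trimethyltrideca-3,7,11-trienyl]-2,8-dimethylchroman-6-ol
Conditions: TBAF, AcOH (buffer), THF, 0 °C → rt, under Ar
Reagents that add atoms: none
Why: Fluoride-mediated desilylation removes the aryl TIPS and secondary TBS ethers under conditions that do not affect the allylic alcohol, the alkenes or either stereocentre.

**Compound list**
1 | 2-methylhydroquinone | Cc1cc(O)ccc1O | starting material
2 | 2-methyl-4-(triisopropylsilyloxy)phenol | Cc1cc(O[Si](C(C)C)(C(C)C)C(C)C)ccc1O | intermediate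
3 | 2-bromo-6-methyl-4-(triisopropylsilyloxy)phenol | Cc1cc(O[Si](C(C)C)(C(C)C)C(C)C)cc(Br)c1O | intermediate
4 | 2-methyl-2-vinyloxirane (racemic) | C=CC1(C)CO1 | starting material
5 | (2S)-2-[2-bromo-6-methyl-4-(TIPS-oxy)phenoxy]-2-methylbut-3-en-1-ol | OC[C@](C)(C=C)Oc1c(C)cc(O[Si](C(C)C)(C(C)C)C(C)C)cc1Br | intermediate
6 | [(2S)-2,8-dimethyl-6-(TIPS-oxy)chroman-2-yl]methanol | OC[C@]1(C)CCc2cc(O[Si](C(C)C)(C(C)C)C(C)C)cc(C)c2O1 | intermediate
7 | [(2S)-2,8-dimethyl-6-(TIPS-oxy)chroman-2-yl]methyl triflate | O=S(=O)(OC[C@]1(C)CCc2cc(O[Si](C(C)C)(C(C)C)C(C)C)cc(C)c2O1)C(F)(F)F | intermediate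
8 | geranyl bromide | CC(C)=CCC/C(C)=C/CBr | starting material
9 | geranyl phenyl sulfone | CC(C)=CCC/C(C)=C/CS(=O)(=O)c1ccccc1 | intermediate
10 | (2E,6E)-2,6-dimethyl-8-(phenylsulfonyl)octa-2,6-dienal | O=C/C(C)=C/CC/C(C)=C/CS(=O)(=O)c1ccccc1 | intermediate
11 | (4R,5E,9E)-5,9-dimethyl-11-(phenylsulfonyl)undeca-1,5,9-trien-4-ol | C=CC[C@@H](O)/C(C)=C/CC/C(C)=C/CS(=O)(=O)c1ccccc1 | intermediate
12 | (2E,6E,8R)-3,7,11-trimethyl-1-(phenylsulfonyl)dodeca-2,6,10-trien-8-ol | CC(C)=CC[C@@H](O)/C(C)=C/CC/C(C)=C/CS(=O)(=O)c1ccccc1 | intermediate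
13 | (8R)-8-(TBS-oxy)farnesyl phenyl sulfone | CC(C)=CC[C@@H](O[Si](C)(C)C(C)(C)C)/C(C)=C/CC/C(C)=C/CS(=O)(=O)c1ccccc1 | intermediate
14 | coupled 2′-sulfonyl bis-silyl ether (C2′ epimers) | CC(C)=CC[C@@H](O[Si](C)(C)C(C)(C)C)/C(C)=C/CC/C(C)=C/C(C[C@]1(C)CCc2cc(O[Si](C(C)C)(C(C)C)C(C)C)cc(C)c2O1)S(=O)(=O)c1ccccc1 | intermediate
15 | 6-O-TIPS, 9′-O-TBS sargachromanol C | CC(C)=CC[C@@H](O[Si](C)(C)C(C)(C)C)/C(C)=C/CC/C(C)=C/CC[C@]1(C)CCc2cc(O[Si](C(C)C)(C(C)C)C(C)C)cc(C)c2O1 | intermediate
16 | sargachromanol C | CC(C)=CC[C@@H](O)/C(C)=C/CC/C(C)=C/CC[C@]1(C)CCc2cc(O)cc(C)c2O1 | target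

**Totals**
- Total steps: 13 (chroman branch 5, side-chain branch 5, end-game 3).
- Longest linear sequence: 8 steps (1 → 2 → 3 → 5 → 6 → 7 → 14 → 15 → 16; the side-chain branch 8 → 13 → 16 is also 8).

**Three steps most likely to fail, with fallbacks**
1. Step 3 (asymmetric etherification with a di-ortho-substituted phenol): the risks are linear versus tertiary attack, the level of ee, and the sense of induction. Fallback: build the chroman by an o-quinone-methide hetero-Diels–Alder of phenol 2 with paraformaldehyde and methyl methacrylate to the racemic chroman-2-carboxylate, reduce with LiAlH4, and obtain (S)-6 by lipase kinetic resolution of the chromanmethanol (or classical resolution of the acid).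
2. Step 4 (hydroboration/intramolecular B-alkyl Suzuki ring closure with a free OH): the risks are protodeboronation and β-hydride elimination. Fallback: Parham cyclisation, i.e. TBS-protect the CH2OH of 5, hydroborate/oxidise to the primary alcohol, convert to the iodide, then Br/Li exchange (t-BuLi) and intramolecular alkylation to close C4–C4a.
3. Step 11 (sulfone-anion alkylation of the neopentyl triflate): the risks are slow SN2 and attack at sulfur. Fallback: change the bond formed to C2′–C3′: oxidise 6 to the aldehyde, methylenate to the (S)-2-vinylchroman, hydroborate with 9-BBN and run an intermolecular B-alkyl Suzuki coupling with an (E)-vinyl iodide side chain (made by Negishi carboalumination/iodination), which gives 15 directly with no sulfone.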